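**Direct plan and its weak points**

A direct plan would use methyl 2,4-dihydroxy-6-propylbenzoate A1 twice. One portion would be benzylated twice to methyl 2,4-bis(benzyloxy)-6-propylbenzoate A2 and saponified to 2,4-bis(benzyloxy)-6-propylbenzoic acid A3. A mixed anhydride of A3 would acylate the free 4-OH of a second A1 to give methyl 4-{[2,4-bis(benzyloxy)-6-propylbenzoyl]oxy}-2-hydroxy-6-propylbenzoate A4. O-Methylation of its chelated ring B phenol would give methyl 4-{[2,4-bis(benzyloxy)-6-propylbenzoyl]oxy}-2-methoxy-6-propylbenzoate A5, and hydrogenolysis would free the two ring A hydroxy groups.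
- The benzylation, the hydrolysis of a doubly ortho-substituted benzoate in hot KOH/DMSO and the final debenzylation would be three of five operations that form no bond of the target.
- The esterification would join a hindered, electron-rich 2,6-disubstituted benzoic acid (slow acyl transfer, decarboxylation under acid) to a phenol with two free OH groups, so regiocontrol would rest only on a hydrogen bond.
- The late methylation with MeI and carbonate would expose the base-labile aryl ester to cleavage or acyl migration; it would be needed only because the two ring B oxygens are not told apart earlier.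

**Retrosynthetic overview of the new route**

- Ring A (the 2,4-dihydroxy-6-propylbenzoyl unit) is a folded tetraketide and is made last, on the oxygen of ring B, from the C10 chain of diketo-dioxinone 18. The key step forms the depside C(=O)–O bond by ketene capture and then the ring A bond between C1 (bearing the depside carbonyl) and C6 (bearing the propyl group) by aldol closure.
- Ring B (phenol 12) is made first by a Diels–Alder reaction of methyl hex-2-ynoate 9 with diene 8 and loss of methanol. This forms its C1–C2 and C5–C6 bonds and delivers the 2-OMe and the free 4-OH already differentiated.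
- Order of ring formation: ring B (step 4), then ring A (step 7). Compound 18 comes in two acylations from 2,2,6-trimethyl-4H-1,3-dioxin-4-one 13.
- The design needs no protecting group, no ester hydrolysis, no coupling of a hindered benzoic acid and no methylation once the depside bond exists. The target is achiral.

Key step: step 7

Remark on the chemistry: compounds 1, 2, 9, 13 and 16 are assumed to be commercial; diene 8 is moisture-sensitive and would be used directly after distillation.

**Route**

Step 1
Reactants: 1 acetyl chloride; 2 1,1-dichloroethene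
Product: 4 4,4-dichlorobut-3-en-2-one, via 4,4,4-trichlorobutan-2-one 3 (not isolated)
Conditions: AlCl3 (1.05 equiv), CH2Cl2, 0 °C to rt; ice/1 M HCl; distillation at reduced pressure (loss of HCl)
Reagents that add atoms: none
Why: Friedel–Crafts-type acylation of an alkene, in which the acylium ion from 1 adds to the CH2 terminus of 2, chloride capture gives 3, and the acidic α-hydrogen allows β-elimination of HCl on heating to the conjugated dichlorovinyl ketone.

Step 2
Reactants: 4 4,4-dichlorobut-3-en-2-one
Product: 6 4,4-dimethoxybut-3-en-2-one, via 4-chloro-4-methoxybut-3-en-2-one 5 (not isolated)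
Conditions: NaOMe (2.05 equiv), MeOH, 0 °C to rt
Reagents that add atoms: sodium methoxide, [Na+].[O-]C
Why: Two successive addition–elimination (vinylic nucleophilic substitution) events at the β-carbon of the enone give a push–pull ketene acetal, which should resist a third addition at this stoichiometry.

Step 3
Reactants: 6 4,4-dimethoxybut-3-en-2-one
Product: 8 1,1-dimethoxy-3-(trimethylsilyloxy)buta-1,3-diene, via lithium enolate 7 (not isolated)
Conditions: LiN(iPr)2 (1.05 equiv), THF, −78 °C; Me3SiCl (1.2 equiv), −78 °C to 0 °C; pentane, filtration, distillation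
Reagents that add atoms: chlorotrimethylsilane, C[Si](C)(C)Cl
Why: Silyl enol ether formation, in which kinetic deprotonation of the only enolisable position (the methyl ketone) and O-silylation give the 2-silyloxy diene.

Step 4
Reactants: 8 1,1-dimethoxy-3-(trimethylsilyloxy)buta-1,3-diene (2.0 equiv); 9 methyl hex-2-ynoate
Product: 12 methyl 4-hydroxy-2-methoxy-6-propylbenzoate, via cyclohexadiene cycloadduct 10 (not isolated), via aryl trimethylsilyl ether 11 (not isolated)
Conditions: neat, 130 °C, sealed tube, 24 h; then 1 M HCl, THF, rt
Reagents that add atoms: none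
Why: Diels–Alder reaction of an electron-rich 1,1-dialkoxy-3-silyloxy diene with an alkynoate followed by aromatisation; the nucleophilic CH2 terminus of 8 should bond to the propyl-bearing β-carbon of 9 and the ketene acetal carbon to the α-carbon, so the ketal ends ortho to the ester and loses methanol to leave the 2-OMe, while the silyl enol ether becomes the free 4-OH on acidic work-up.

Step 5
Reactants: 13 2,2,6-trimethyl-4H-1,3-dioxin-4-one (2.0 equiv); 1 acetyl chloride (1.0 equiv)
Product: 15 2,2-dimethyl-6-(2-oxopropyl)-4H-1,3-dioxin-4-one, via lithium dienolate 14 (not isolated)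
Conditions: LiN(SiMe3)2 (2.0 equiv), THF, −78 °C; 1, −78 °C; 1 M HCl
Reagents that add atoms: none
Why: Vinylogous Claisen-type acylation, in which the dienolate from γ-deprotonation is C-acylated at its exocyclic carbon and the second equivalent of dienolate takes up the more acidic product so that it is not acylated again.

Step 6
Reactants: 15 2,2-dimethyl-6-(2-oxopropyl)-4H-1,3-dioxin-4-one; 16 N-methoxy-N-methylbutanamide (0.9 equiv)
Product: 18 6-(2,4-dioxoheptyl)-2,2-dimethyl-4H-1,3-dioxin-4-one, via dilithium dienediolate 17 (not isolated)
Conditions: LiN(iPr)2 (2.1 equiv), THF, −78 °C to −40 °C; 16, −78 °C to −20 °C; 1 M HCl to pH 3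
Reagents that add atoms: none
Why: Crossed Claisen-type acylation of a dianion, which should react at its last-formed, most nucleophilic terminal carbon with the N-methoxy-N-methylamide; the chelated tetrahedral adduct holds until work-up, so no second acylation occurs.

Step 7
Reactants: 18 6-(2,4-dioxoheptyl)-2,2-dimethyl-4H-1,3-dioxin-4-one (1.2 equiv); 12 methyl 4-hydroxy-2-methoxy-6-propylbenzoate
Product: 22 methyl 4-[(2,4-dihydroxy-6-propylbenzoyl)oxy]-2-methoxy-6-propylbenzoate, via acylketene 19 (not isolated), via aryl triketo ester 20 (not isolated), via aldol adduct 21 (not isolated)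
Conditions: toluene (0.2 M), 110 °C, 1 h, N2 stream to remove acetone; then Et3N (2 equiv), CH2Cl2, 0 °C to rt; then CF3CO2H (5 equiv), rt
Reagents that add atoms: none
Why: Thermal retro-hetero-Diels–Alder fragmentation of the dioxinone ring of 18 releases acetone and acylketene 19, which the single free OH of 12 captures to give aryl 3,5,7-trioxodecanoate 20; Et3N then lets the enolate carbon C2 (between the aryl ester and the C3 ketone) add to the C7 ketone, and acid removes water from 21 so that the cyclohexanedione enolises to the resorcinol ring A. The closest known reaction type is the ketene trapping and late-stage aldol aromatisation of diketo-dioxinones to 6-alkyl-2,4-dihydroxybenzoate esters, together with the acetoacetylation of phenols by dioxinone-derived acylketenes. Ring A closes in a 6-(enolendo)-exo-trig aldol mode that forms the bond between its C1 and C6, and loss of water with gain of aromaticity makes the closure irreversible. No stereocentre remains, since the two that appear in 21 are destroyed on aromatisation. The step needs capture of 19 by the phenol ahead of intramolecular O-acylation to a pyrone, and aldol closure ahead of Claisen closure (C6 onto C1) or lactonisation, both of which would expel the aryloxide; the first is served by a concentrated solution and an unhindered phenol OH, and the second rests on the high acidity of C2–H next to the aryl ester, the unhindered propyl ketone, and a weak non-nucleophilic amine base at or below room temperature in place of alkoxide or carbonate in methanol.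

**Compound list**

1 | acetyl chloride | CC(=O)Cl | starting material
2 | 1,1-dichloroethene | C=C(Cl)Cl | starting material
3 | 4,4,4-trichlorobutan-2-one (forms in the flask in step 1) | CC(=O)CC(Cl)(Cl)Cl | intermediate
4 | 4,4-dichlorobut-3-en-2-one | CC(=O)C=C(Cl)Cl | intermediate
5 | 4-chloro-4-methoxybut-3-en-2-one (forms in the flask in step 2; double-bond geometry not controlled) | CC(=O)C=C(Cl)OC | intermediate
6 | 4,4-dimethoxybut-3-en-2-one | CC(=O)C=C(OC)OC | intermediate
7 | lithium 4,4-dimethoxybuta-1,3-dien-2-olate (forms in the flask in step 3) | [Li+].[O-]C(=C)C=C(OC)OC | intermediate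
8 | 1,1-dimethoxy-3-(trimethylsilyloxy)buta-1,3-diene | C=C(O[Si](C)(C)C)C=C(OC)OC | intermediate
9 | methyl hex-2-ynoate | CCCC#CC(=O)OC | starting material
10 | methyl 6,6-dimethoxy-2-propyl-4-(trimethylsilyloxy)cyclohexa-1,4-diene-1-carboxylate (forms in the flask in step 4) | CCCC1=C(C(=O)OC)C(OC)(OC)C=C(O[Si](C)(C)C)C1 | intermediate
11 | methyl 2-methoxy-6-propyl-4-(trimethylsilyloxy)benzoate (forms in the flask in step 4) | CCCc1cc(O[Si](C)(C)C)cc(OC)c1C(=O)OC | intermediate
12 | methyl 4-hydroxy-2-methoxy-6-propylbenzoate (ring B) | CCCc1cc(O)cc(OC)c1C(=O)OC | intermediate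
13 | 2,2,6-trimethyl-4H-1,3-dioxin-4-one | CC1=CC(=O)OC(C)(C)O1 | starting material
14 | lithium 2,2-dimethyl-6-methylidene-6H-1,3-dioxin-4-olate (forms in the flask in step 5) | [Li+].C=C1C=C([O-])OC(C)(C)O1 | intermediate
15 | 2,2-dimethyl-6-(2-oxopropyl)-4H-1,3-dioxin-4-one | CC(=O)CC1=CC(=O)OC(C)(C)O1 | intermediate
16 | N-methoxy-N-methylbutanamide | CCCC(=O)N(C)OC | starting material
17 | dilithium 2,2-dimethyl-6-(2-oxidoprop-2-en-1-ylidene)-6H-1,3-dioxin-4-olate (forms in the flask in step 6) | [Li+].[Li+].C=C([O-])C=C1C=C([O-])OC(C)(C)O1 | intermediate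
18 | 6-(2,4-dioxoheptyl)-2,2-dimethyl-4H-1,3-dioxin-4-one | CCCC(=O)CC(=O)CC1=CC(=O)OC(C)(C)O1 | intermediate
19 | 3,5,7-trioxodec-1-en-1-one (acylketene; forms in the flask in step 7) | CCCC(=O)CC(=O)CC(=O)C=C=O | intermediate
20 | 3-methoxy-4-(methoxycarbonyl)-5-propylphenyl 3,5,7-trioxodecanoate (forms in the flask in step 7) | CCCC(=O)CC(=O)CC(=O)CC(=O)Oc1cc(CCC)c(C(=O)OC)c(OC)c1 | intermediate
21 | 3-methoxy-4-(methoxycarbonyl)-5-propylphenyl 2-hydroxy-4,6-dioxo-2-propylcyclohexane-1-carboxylate (forms in the flask in step 7; mixture of stereoisomers and enol forms) | CCCC1(O)CC(=O)CC(=O)C1C(=O)Oc1cc(CCC)c(C(=O)OC)c(OC)c1 | intermediate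
22 | methyl 4-[(2,4-dihydroxy-6-propylbenzoyl)oxy]-2-methoxy-6-propylbenzoate (CNP0177078.0, C22H26O7, achiral) | CCCc1cc(O)cc(O)c1C(=O)Oc1cc(CCC)c(C(=O)OC)c(OC)c1 | target

**Step count and risks**

Total step count: 7. Longest linear sequence: 5 steps (steps 1, 2, 3, 4 and 7); steps 5 and 6 form the second branch.

The three steps most likely to fail:

Step 7. Capture of acylketene 19 by the electron-poor phenol may be slower than intramolecular O-acylation of the enolised diketone, which would give a pyrone. Under base, the aryloxide may also be expelled from 20 by Claisen closure, lactonisation or return to the ketene before the aldol closes. The fallback closes ring A before the ester is made; it sets out from 18 and 12 and comes back at 22. Treatment of 18 with Et3N in CH2Cl2 should close the ring by the same aldol mode onto the intact dioxinone and give 7-hydroxy-2,2-dimethyl-5-propyl-4H-1,3-benzodioxin-4-one F1. Benzylation (BnBr, K2CO3, acetone) should give 7-(benzyloxy)-2,2-dimethyl-5-propyl-4H-1,3-benzodioxin-4-one F2. Irradiation of F2 at 300 nm in CH2Cl2 in the presence of 12 should expel acetone, and the quinone ketene so formed should acylate the phenol to give methyl 4-{[4-(benzyloxy)-2-hydroxy-6-propylbenzoyl]oxy}-2-methoxy-6-propylbenzoate F3. Hydrogenolysis (H2, 10% Pd/C, EtOAc, rt) should then give 22.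

Step 4. The β-alkyl alkynoate is a sluggish dienophile, so the diene may decay thermally or hydrolyse before it adds. The fallback builds ring B from the polyketide chain instead; it sets out from 18 and comes back at 12. Heating 18 with methanol in toluene at 110 °C, then K2CO3 in MeOH and HCl in MeOH (ketene trapping and aldol aromatisation on an alkyl ester, where no aryloxide can be lost) should give methyl 2,4-dihydroxy-6-propylbenzoate F4. BnBr (1.05 equiv) with K2CO3 in acetone should benzylate only the non-chelated 4-OH and give methyl 4-(benzyloxy)-2-hydroxy-6-propylbenzoate F5. MeI with K2CO3 in DMF should give methyl 4-(benzyloxy)-2-methoxy-6-propylbenzoate F6, and hydrogenolysis (H2, 10% Pd/C) should give 12.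

Step 6. Proton transfer between the dianion and the amide or product, attack at the dioxinone carbonyl, or premature aldol aromatisation of 18 during work-up may erode the acylation. The fallback replaces the dianion by soft enolisation and a decarboxylative unmasking; it sets out from 13 and comes back at 18. Dienolate 14 (from 13 and LiN(SiMe3)2) would be acylated with allyl 3-chloro-3-oxopropanoate to give allyl 4-(2,2-dimethyl-4-oxo-4H-1,3-dioxin-6-yl)-3-oxobutanoate F7. MgCl2, pyridine and butanoyl chloride in CH2Cl2 should C-acylate its doubly activated methylene and give allyl 2-[(2,2-dimethyl-4-oxo-4H-1,3-dioxin-6-yl)acetyl]-3-oxohexanoate F8. Pd(PPh3)4 (zerovalent palladium) with morpholine should remove the allyl group, and loss of CO2 should give 18.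

**Further compounds**

F1 | step 7 | 7-hydroxy-2,2-dimethyl-5-propyl-4H-1,3-benzodioxin-4-one | CCCc1cc(O)cc2OC(C)(C)OC(=O)c12
F2 | step 7 | 7-(benzyloxy)-2,2-dimethyl-5-propyl-4H-1,3-benzodioxin-4-one | CCCc1cc(OCc3ccccc3)cc2OC(C)(C)OC(=O)c12
F3 | step 7 | methyl 4-{[4-(benzyloxy)-2-hydroxy-6-propylbenzoyl]oxy}-2-methoxy-6-propylbenzoate | CCCc1cc(OCc2ccccc2)cc(O)c1C(=O)Oc1cc(CCC)c(C(=O)OC)c(OC)c1
F4 | step 4 | methyl 2,4-dihydroxy-6-propylbenzoate | CCCc1cc(O)cc(O)c1C(=O)OC
F5 | step 4 | methyl 4-(benzyloxy)-2-hydroxy-6-propylbenzoate | CCCc1cc(OCc2ccccc2)cc(O)c1C(=O)OC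
F6 | step 4 | methyl 4-(benzyloxy)-2-methoxy-6-propylbenzoate | CCCc1cc(OCc2ccccc2)cc(OC)c1C(=O)OC
F7 | step 6 | allyl 4-(2,2-dimethyl-4-oxo-4H-1,3-dioxin-6-yl)-3-oxobutanoate | C=CCOC(=O)CC(=O)CC1=CC(=O)OC(C)(C)O1
F8 | step 6 | allyl 2-[(2,2-dimethyl-4-oxo-4H-1,3-dioxin-6-yl)acetyl]-3-oxohexanoate | CCCC(=O)C(C(=O)OCC=C)C(=O)CC1=CC(=O)OC(C)(C)O1
A1 | direct plan | methyl 2,4-dihydroxy-6-propylbenzoate | CCCc1cc(O)cc(O)c1C(=O)OC
A2 | direct plan | methyl 2,4-bis(benzyloxy)-6-propylbenzoate | CCCc1cc(OCc2ccccc2)cc(OCc2ccccc2)c1C(=O)OC
A3 | direct plan | 2,4-bis(benzyloxy)-6-propylbenzoic acid | CCCc1cc(OCc2ccccc2)cc(OCc2ccccc2)c1C(=O)O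
A4 | direct plan | methyl 4-{[2,4-bis(benzyloxy)-6-propylbenzoyl]oxy}-2-hydroxy-6-propylbenzoate | CCCc1cc(OCc2ccccc2)cc(OCc2ccccc2)c1C(=O)Oc1cc(CCC)c(C(=O)OC)c(O)c1
A5 | direct plan | methyl 4-{[2,4-bis(benzyloxy)-6-propylbenzoyl]oxy}-2-methoxy-6-propylbenzoate | CCCc1cc(OCc2ccccc2)cc(OCc2ccccc2)c1C(=O)Oc1cc(CCC)c(C(=O)OC)c(OC)c1
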